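The target, the nonadecyl ester of 3-(4-hydroxyphenyl)propanoic acid, has one ring (the para-hydroxyphenyl ring) and no stereocentre. Everything rests on cutting the straight, unfunctionalised O-alkyl chain between C4 and C5, counted from the ester oxygen. The key step exploits exactly this featureless C1–C19 chain: any C–C bond in it can be made as an alkene and then erased. The precursor is the pent-4-enyl ester of the acid, carrying the free phenol and a terminal alkene three sp3 carbons away from oxygen. Ruthenium-catalysed cross-metathesis with 1-hexadecene attaches C5–C19 in one operation, forming C4=C5 with loss of ethylene; hydrogenation finishes the synthesis.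

Key step: step 2

Remark (assumption): the cross-metathesis product is expected as an E/Z mixture. It is named and drawn as the E isomer, and both isomers lead to the same saturated ester.
Remark (carbon count): the pent-4-enyl group supplies C1–C4 and loses its fifth carbon. Hexadec-1-ene supplies C5–C19 and loses its C1. This gives 4 + 15 = 19 chain carbons, as the target requires.

Step 1
Reactants: 1 phloretic acid [3-(4-hydroxyphenyl)propanoic acid]; 2 pent-4-en-1-ol
Product: 3 pent-4-enyl 3-(4-hydroxyphenyl)propanoate
Conditions: 2 (2 equiv), p-TsOH·H2O (5 mol%), toluene, Dean–Stark, reflux
Reagents that add atoms: none
Why: Fischer esterification, in which only the aliphatic alcohol attacks the protonated acid because the phenol oxygen is too weak a nucleophile under acid catalysis, azeotropic removal of water drives the equilibrium, the isolated terminal alkene is inert to catalytic sulfonic acid, and no stereocentre is formed.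

Step 2
Reactants: 3 pent-4-enyl 3-(4-hydroxyphenyl)propanoate; 4 hexadec-1-ene (1-hexadecene)
Product: 5 (E)-nonadec-4-enyl 3-(4-hydroxyphenyl)propanoate (E/Z mixture, used as such)
Conditions: 4 (5 equiv), second-generation Grubbs catalyst (H2IMes)(PCy3)Cl2Ru=CHPh (3 mol%), 1,4-benzoquinone (10 mol%), CH2Cl2 (0.1 M), 40 °C, slow N2 sweep; silica gel chromatography
Reagents that add atoms: none
Why: Olefin cross-metathesis by the Chauvin mechanism: after loss of PCy3 the 14-electron ruthenium alkylidene adds to each terminal alkene in a [2+2] sense, the ruthenacyclobutane cleaves the other way, and the two =CH2 ends of 3 and 4 leave as ethylene while the C4 and C5 alkylidene halves are joined. The closest known reaction type is the cross-metathesis of two unhindered monosubstituted alkenes, both type 1 partners that homodimerise quickly and reversibly. One skeletal bond (C4=C5) forms, no ring closes and no stereocentre arises; the alkene geometry settles under thermodynamic control toward E and is of no consequence because step 3 removes it. The first selectivity needed is cross-coupling over self-coupling of 3, which is secured together by the surplus of cheap 4, the re-entry of any ester homodimer into the equilibrium by secondary metathesis, and the venting of ethylene. The second is positional fidelity, since ruthenium hydride chain-walking before metathesis would shift the chain length by one carbon and such homologues could not be removed after hydrogenation; 1,4-benzoquinone as hydride scavenger, the mild temperature and isomer-free 4 (99% grade) guard against it. In 3 the three sp3 carbons between alkene and ester oxygen rule out a deactivating carbonyl chelate, phenol and ester are inert to the carbene so no protection is spent, and the polar phenol lets all hydrocarbon material be washed off silica with hexane before 5 is eluted.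

Step 3
Reactants: 5 (E)-nonadec-4-enyl 3-(4-hydroxyphenyl)propanoate (E/Z mixture)
Product: 6 nonadecyl 3-(4-hydroxyphenyl)propanoate (target)
Conditions: H2 (1 atm), 10% Pd/C, EtOAc, rt
Reagents that add atoms: none
Why: Heterogeneous catalytic hydrogenation, in which syn addition of H2 to the unhindered 1,2-disubstituted alkene on palladium is far faster than any attack on the phenol ring, the ester C–O bond is neither allylic nor benzylic and so resists hydrogenolysis, and both alkene isomers converge on the achiral target.

Compound list
1 | phloretic acid, 3-(4-hydroxyphenyl)propanoic acid | OC(=O)CCc1ccc(O)cc1 | starting material
2 | pent-4-en-1-ol | C=CCCCO | starting material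
3 | pent-4-enyl 3-(4-hydroxyphenyl)propanoate | C=CCCCOC(=O)CCc1ccc(O)cc1 | intermediate
4 | hexadec-1-ene (1-hexadecene) | CCCCCCCCCCCCCCC=C | starting material
5 | (E)-nonadec-4-enyl 3-(4-hydroxyphenyl)propanoate | CCCCCCCCCCCCCC/C=C/CCCOC(=O)CCc1ccc(O)cc1 | intermediate
6 | nonadecyl 3-(4-hydroxyphenyl)propanoate | CCCCCCCCCCCCCCCCCCCOC(=O)CCc1ccc(O)cc1 | target

Total step count: 3
Longest linear sequence: 3

Steps most likely to fail

1. Step 2. The risks are statistical scrambling with self-coupling of the ester, early death of the catalyst, and double-bond migration ahead of metathesis that blurs the chain length. The fallback builds the C19 chain without any alkene, as C16 + C3, and attaches the acid last. It sets out from 1 and comes back to the route at 6. Purchased 1-bromohexadecane and Mg in THF give hexadecylmagnesium bromide F1. This opens oxetane under CuI catalysis (THF, 0 °C to reflux, dilute HCl work-up) to give nonadecan-1-ol F2. Fischer esterification of 1 with F2 under the conditions of step 1 then gives 6 directly, so 3, 4 and 5 are bypassed. The chain length is fixed by the two building blocks, so no homologue can arise.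

2. Step 1. The risks are stalling of the equilibrium if water removal is inefficient, acid-induced ring closure of the pentenol onto its own alkene (which drains the alcohol), and slight acylation of the phenol. The fallback makes the ester by forming the O–alkyl bond instead of the acyl–O bond. It sets out from 1 and comes back at 3. KHCO3 (1.1 equiv) in DMF deprotonates only the carboxylic acid to give potassium 3-(4-hydroxyphenyl)propanoate F3. SN2 reaction of this salt with 5-bromopent-1-ene (40 °C) gives 3. The phenol stays protonated with this weak base and is not alkylated, and no acid touches the alkene.

3. Step 3. The risks are slow hydrogen uptake through poisoning of the palladium surface by ruthenium or phosphine residues, and palladium-mediated migration of the double bond toward the oxygen before saturation, which would open a path to C–O hydrogenolysis. The fallback is a metal-free diimide reduction. It sets out from 5 and comes back at 6. p-Toluenesulfonyl hydrazide (excess, added in portions) and NaOAc in refluxing THF/H2O release diimide F4. This transfers two hydrogens to the alkene in a concerted syn fashion through a six-membered transition state and leaves arene, phenol and ester untouched.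

Further compounds
F1 | step 2 | hexadecylmagnesium bromide | CCCCCCCCCCCCCCCC[Mg]Br
F2 | step 2 | nonadecan-1-ol | CCCCCCCCCCCCCCCCCCCO
F3 | step 1 | potassium 3-(4-hydroxyphenyl)propanoate | [K+].[O-]C(=O)CCc1ccc(O)cc1
F4 | step 3 | diimide | N=N
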